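**Retrosynthetic overview**
1. Last bond: C5–C6 of the trienoic acid, by a ring-opening alkenyl–alkenyl coupling of 2H-pyran-2-one with an (E)-β-boryl aryl enone (the proposed new step). The two ring alkenes become the 2Z,4Z diene and the lactone becomes the free CO2H, so the triene meets no later reagent.
2. The β-boryl enone comes from a salicylaldehyde (ethynyl addition, alkyne hydroboration, oxidation); the CHO comes from ortho-formylation of the phenol.
3. The (E)-enoate arm comes from hydroboration/B-alkyl Suzuki coupling of an (R)-3-arylbut-1-ene with tert-butyl (E)-3-iodoacrylate.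
4. The benzylic stereocentre comes from asymmetric hydrovinylation of a 2-silyloxystyrene made from 2-hydroxy-5-methoxybenzaldehyde.
5. Rings: the benzene ring is bought; no ring is built, and one ring (the pyranone) is opened in the last step.

Assumption: tert-butyl (2E)-3-iodoprop-2-enoate and 2H-pyran-2-one are bought as such; the hydrovinylation ligand antipode that gives the R product is identified on the first run (the other antipode gives S).

**Route**

Step 1
Reactants: 1 2-hydroxy-5-methoxybenzaldehyde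
Product: 2 2-[(tert-butyldimethylsilyl)oxy]-5-methoxybenzaldehyde
Conditions: TBSCl, imidazole, DMF, rt
Reagents that add atoms: tert-butyldimethylsilyl chloride (TBSCl), CC(C)(C)[Si](C)(C)Cl
Why: Imidazole-promoted O-silylation masks the phenol so that the Wittig base and the cationic nickel hydride of step 3 see no acidic OH.

Step 2
Reactants: 2 2-[(tert-butyldimethylsilyl)oxy]-5-methoxybenzaldehyde
Product: 3 tert-butyl(2-ethenyl-4-methoxyphenoxy)dimethylsilane
Conditions: Ph3PCH3Br, KOtBu, THF, 0 °C to rt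
Reagents that add atoms: methyltriphenylphosphonium bromide, C[P+](c1ccccc1)(c1ccccc1)c1ccccc1.[Br-]
Why: Wittig methylenation of a non-enolisable aryl aldehyde with the unstabilised ylide; no stereocentre is formed.

Step 3
Reactants: 3 tert-butyl(2-ethenyl-4-methoxyphenoxy)dimethylsilane
Product: 4 tert-butyl{2-[(2R)-but-3-en-2-yl]-4-methoxyphenoxy}dimethylsilane
Conditions: ethylene (1 atm), [Ni(η3-C3H5)Br]2 (1 mol %), binaphthol/bis(1-phenylethyl)amine phosphoramidite (2 mol %, antipode giving R), Na[B(3,5-(CF3)2C6H3)4] (2.5 mol %), CH2Cl2, −70 °C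
Reagents that add atoms: ethylene, C=C
Why: Nickel-catalysed asymmetric hydrovinylation: the vinylarene inserts into a chiral cationic nickel hydride to give an η3-benzyl nickel species that takes up ethylene and β-hydride-eliminates, so the chosen ligand antipode sets the benzylic centre as R and only the branched 3-arylbut-1-ene forms at −70 °C.

Step 4
Reactants: 4 tert-butyl{2-[(2R)-but-3-en-2-yl]-4-methoxyphenoxy}dimethylsilane; 5 tert-butyl (2E)-3-iodoprop-2-enoate
Product: 7 tert-butyl (2E,6R)-6-{2-[(tert-butyldimethylsilyl)oxy]-5-methoxyphenyl}hept-2-enoate, via B-alkyl-9-BBN adduct 6 (not isolated)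
Conditions: 9-BBN, THF, rt; then 5, Pd(dppf)Cl2 (5 mol %), AsPh3 (5 mol %), aq K3PO4, DMF, rt
Reagents that add atoms: 9-borabicyclo[3.3.1]nonane (9-BBN-H), [H]B1C2CCCC1CCC2 (its boryl group is held in 6 and leaves again on the way to 7)
Why: Anti-Markovnikov hydroboration with 9-BBN followed by B-alkyl Suzuki–Miyaura coupling with the very reactive β-iodoacrylate at room temperature keeps the E geometry of 5 and does not touch the benzylic centre.

Step 5
Reactants: 7 tert-butyl (2E,6R)-6-{2-[(tert-butyldimethylsilyl)oxy]-5-methoxyphenyl}hept-2-enoate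
Product: 8 tert-butyl (2E,6R)-6-(2-hydroxy-5-methoxyphenyl)hept-2-enoate
Conditions: KHF2, MeOH, rt
Reagents that add atoms: none
Why: Fluoride cleavage of the aryl silyl ether (KHF2 is selective for phenolic TBS ethers) leaves the tert-butyl enoate untouched and frees the OH that directs step 6.

Step 6
Reactants: 8 tert-butyl (2E,6R)-6-(2-hydroxy-5-methoxyphenyl)hept-2-enoate
Product: 10 tert-butyl (2E,6R)-6-(3-formyl-2-hydroxy-5-methoxyphenyl)hept-2-enoate, via ortho-hydroxymethyl phenol 9 (not isolated)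
Conditions: MgCl2, Et3N, (CH2O)n, MeCN, reflux; then 1 M HCl
Reagents that add atoms: paraformaldehyde (reacts as formaldehyde), C=O
Why: Magnesium-mediated ortho-formylation of a phenol (Casnati–Skattebøl): the magnesium phenoxide delivers formaldehyde to the only free ortho position, and a second formaldehyde oxidises the benzylic alkoxide by hydride transfer.

Step 7
Reactants: 10 tert-butyl (2E,6R)-6-(3-formyl-2-hydroxy-5-methoxyphenyl)hept-2-enoate
Product: 11 tert-butyl (2E,6R)-6-[3-formyl-5-methoxy-2-(methoxymethoxy)phenyl]hept-2-enoate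
Conditions: MOMCl, iPr2NEt, CH2Cl2, 0 °C to reflux
Reagents that add atoms: chloromethyl methyl ether (MOMCl), COCCl
Why: O-alkylation of the phenol gives a MOM ether that blocks phenoxide and quinone-methide chemistry in steps 8 to 10 and is acid-labile like the tert-butyl ester.

Step 8
Reactants: 11 tert-butyl (2E,6R)-6-[3-formyl-5-methoxy-2-(methoxymethoxy)phenyl]hept-2-enoate
Product: 12 tert-butyl (2E,6R)-6-[3-(1-hydroxyprop-2-yn-1-yl)-5-methoxy-2-(methoxymethoxy)phenyl]hept-2-enoate (about 1:1 carbinol epimers)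
Conditions: HC≡CMgBr, THF, −78 to −20 °C; then aq NH4Cl
Reagents that add atoms: ethynylmagnesium bromide, C#C[Mg]Br
Why: Grignard addition: the acetylide adds to the chelated aryl aldehyde far faster than to the hindered tert-butyl enoate at low temperature; the new carbinol centre forms as a mixture and is erased in step 10.

Step 9
Reactants: 12 tert-butyl (2E,6R)-6-[3-(1-hydroxyprop-2-yn-1-yl)-5-methoxy-2-(methoxymethoxy)phenyl]hept-2-enoate
Product: 14 tert-butyl (2E,6R)-6-{3-[(2E)-1-hydroxy-3-(4,4,5,5-tetramethyl-1,3,2-dioxaborolan-2-yl)prop-2-en-1-yl]-5-methoxy-2-(methoxymethoxy)phenyl}hept-2-enoate, via O-borylated alkenylboronate 13 (not isolated)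
Conditions: HBpin (2.5 equiv), Cp2Zr(H)Cl (10 mol %), Et3N (10 mol %), THF, 50 °C; then aq NH4Cl
Reagents that add atoms: pinacolborane (HBpin), [H]B1OC(C)(C)C(C)(C)O1
Why: Zirconium-catalysed syn, anti-Markovnikov hydroboration of the terminal alkyne gives only the (E)-alkenylboronate; the free OH is O-borylated in the flask and released on work-up, and the enoate is inert to HBpin.

Step 10
Reactants: 14 tert-butyl (2E,6R)-6-{3-[(2E)-1-hydroxy-3-(4,4,5,5-tetramethyl-1,3,2-dioxaborolan-2-yl)prop-2-en-1-yl]-5-methoxy-2-(methoxymethoxy)phenyl}hept-2-enoate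
Product: 15 tert-butyl (2E,6R)-6-{5-methoxy-2-(methoxymethoxy)-3-[(2E)-3-(4,4,5,5-tetramethyl-1,3,2-dioxaborolan-2-yl)prop-2-enoyl]phenyl}hept-2-enoate
Conditions: Dess–Martin periodinane, CH2Cl2, 0 °C to rt
Reagents that add atoms: none
Why: Dess–Martin oxidation of the allylic, benzylic alcohol gives the enone under neutral conditions that the alkenyl-Bpin, MOM and ester groups tolerate; the conjugated alkene stays E.

Step 11
Reactants: 15 tert-butyl (2E,6R)-6-{5-methoxy-2-(methoxymethoxy)-3-[(2E)-3-(4,4,5,5-tetramethyl-1,3,2-dioxaborolan-2-yl)prop-2-enoyl]phenyl}hept-2-enoate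
Product: 16 (2E,6R)-6-{2-hydroxy-5-methoxy-3-[(2E)-3-(4,4,5,5-tetramethyl-1,3,2-dioxaborolan-2-yl)prop-2-enoyl]phenyl}hept-2-enoic acid
Conditions: TFA/CH2Cl2 (1:4), H2O (5 equiv), 0 °C to rt
Reagents that add atoms: none
Why: Acidolysis of the MOM acetal (activated by the ortho carbonyl) and of the tert-butyl ester is done before the acid-sensitive triene exists; the alkenyl-Bpin and the E enone survive TFA at room temperature.

Step 12
Reactants: 16 (2E,6R)-6-{2-hydroxy-5-methoxy-3-[(2E)-3-(4,4,5,5-tetramethyl-1,3,2-dioxaborolan-2-yl)prop-2-enoyl]phenyl}hept-2-enoic acid; 17 2H-pyran-2-one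
Product: 18 (2Z,4Z,6E)-8-{3-[(2R,5E)-6-carboxyhex-5-en-2-yl]-2-hydroxy-5-methoxyphenyl}-8-oxoocta-2,4,6-trienoic acid
Conditions: 17 (1.5 equiv), Ni(cod)2 (10 mol %), PCy3 (20 mol %), K3PO4 (3.5 equiv), H2O (5 equiv), degassed THF, 40 °C, dark; then pH 4 buffer
Reagents that add atoms: none
Why: Proposed new method: stereoretentive ring-opening Suzuki–Miyaura coupling of a 2-pyranone. Zerovalent nickel/PCy3 binds C5=C6 of 17 and inserts into the C6–O bond (an alkenyl carboxylate C–O bond; the reverse of the C–O reductive elimination that closes 2-pyranones on nickel) to give a seven-membered (Z,Z)-dienyl carboxylate of divalent nickel; the nickel-bound carboxylate acts as internal base for boron-to-nickel transfer of the (E)-alkenyl group of 16, and C(sp2)–C(sp2) reductive elimination releases the (2Z,4Z,6E)-trienoate with both ring alkenes kept Z and the lactone unveiled as CO2H. The closest known reaction types are nickel-catalysed Suzuki–Miyaura coupling of alkenyl and aryl pivalates or acetates through C(sp2)–O oxidative addition, and the ring-opening of 2-pyranones by organometallic 1,6-addition, which gives the 2Z,4E isomer instead.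

**Compound list**

1 | 2-hydroxy-5-methoxybenzaldehyde | COc1ccc(O)c(C=O)c1 | starting material
2 | 2-[(tert-butyldimethylsilyl)oxy]-5-methoxybenzaldehyde | COc1ccc(O[Si](C)(C)C(C)(C)C)c(C=O)c1 | intermediate
3 | tert-butyl(2-ethenyl-4-methoxyphenoxy)dimethylsilane | COc1ccc(O[Si](C)(C)C(C)(C)C)c(C=C)c1 | intermediate
4 | tert-butyl{2-[(2R)-but-3-en-2-yl]-4-methoxyphenoxy}dimethylsilane | COc1ccc(O[Si](C)(C)C(C)(C)C)c([C@H](C)C=C)c1 | intermediate
5 | tert-butyl (2E)-3-iodoprop-2-enoate | CC(C)(C)OC(=O)/C=C/I | starting material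
6 | 9-[(3R)-3-{2-[(tert-butyldimethylsilyl)oxy]-5-methoxyphenyl}butyl]-9-borabicyclo[3.3.1]nonane (B-alkyl-9-BBN adduct, not isolated) | COc1ccc(O[Si](C)(C)C(C)(C)C)c([C@H](C)CCB2C3CCCC2CCC3)c1 | intermediate
7 | tert-butyl (2E,6R)-6-{2-[(tert-butyldimethylsilyl)oxy]-5-methoxyphenyl}hept-2-enoate | COc1ccc(O[Si](C)(C)C(C)(C)C)c([C@H](C)CC/C=C/C(=O)OC(C)(C)C)c1 | intermediate
8 | tert-butyl (2E,6R)-6-(2-hydroxy-5-methoxyphenyl)hept-2-enoate | COc1ccc(O)c([C@H](C)CC/C=C/C(=O)OC(C)(C)C)c1 | intermediate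
9 | tert-butyl (2E,6R)-6-[2-hydroxy-3-(hydroxymethyl)-5-methoxyphenyl]hept-2-enoate (ortho-hydroxymethyl phenol, present as its magnesium salt, not isolated) | COc1cc(CO)c(O)c([C@H](C)CC/C=C/C(=O)OC(C)(C)C)c1 | intermediate
10 | tert-butyl (2E,6R)-6-(3-formyl-2-hydroxy-5-methoxyphenyl)hept-2-enoate | COc1cc(C=O)c(O)c([C@H](C)CC/C=C/C(=O)OC(C)(C)C)c1 | intermediate
11 | tert-butyl (2E,6R)-6-[3-formyl-5-methoxy-2-(methoxymethoxy)phenyl]hept-2-enoate | COc1cc(C=O)c(OCOC)c([C@H](C)CC/C=C/C(=O)OC(C)(C)C)c1 | intermediate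
12 | tert-butyl (2E,6R)-6-[3-(1-hydroxyprop-2-yn-1-yl)-5-methoxy-2-(methoxymethoxy)phenyl]hept-2-enoate (mixture of carbinol epimers) | COc1cc(C(O)C#C)c(OCOC)c([C@H](C)CC/C=C/C(=O)OC(C)(C)C)c1 | intermediate
13 | tert-butyl (2E,6R)-6-{5-methoxy-2-(methoxymethoxy)-3-[(2E)-3-(4,4,5,5-tetramethyl-1,3,2-dioxaborolan-2-yl)-1-[(4,4,5,5-tetramethyl-1,3,2-dioxaborolan-2-yl)oxy]prop-2-en-1-yl]phenyl}hept-2-enoate (O-borylated alkenylboronate, not isolated) | COc1cc(C(OB2OC(C)(C)C(C)(C)O2)/C=C/B2OC(C)(C)C(C)(C)O2)c(OCOC)c([C@H](C)CC/C=C/C(=O)OC(C)(C)C)c1 | intermediate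
14 | tert-butyl (2E,6R)-6-{3-[(2E)-1-hydroxy-3-(4,4,5,5-tetramethyl-1,3,2-dioxaborolan-2-yl)prop-2-en-1-yl]-5-methoxy-2-(methoxymethoxy)phenyl}hept-2-enoate | COc1cc(C(O)/C=C/B2OC(C)(C)C(C)(C)O2)c(OCOC)c([C@H](C)CC/C=C/C(=O)OC(C)(C)C)c1 | intermediate
15 | tert-butyl (2E,6R)-6-{5-methoxy-2-(methoxymethoxy)-3-[(2E)-3-(4,4,5,5-tetramethyl-1,3,2-dioxaborolan-2-yl)prop-2-enoyl]phenyl}hept-2-enoate | COc1cc(C(=O)/C=C/B2OC(C)(C)C(C)(C)O2)c(OCOC)c([C@H](C)CC/C=C/C(=O)OC(C)(C)C)c1 | intermediate
16 | (2E,6R)-6-{2-hydroxy-5-methoxy-3-[(2E)-3-(4,4,5,5-tetramethyl-1,3,2-dioxaborolan-2-yl)prop-2-enoyl]phenyl}hept-2-enoic acid | COc1cc(C(=O)/C=C/B2OC(C)(C)C(C)(C)O2)c(O)c([C@H](C)CC/C=C/C(=O)O)c1 | intermediate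
17 | 2H-pyran-2-one | O=C1C=CC=CO1 | starting material
18 | (2Z,4Z,6E)-8-{3-[(2R,5E)-6-carboxyhex-5-en-2-yl]-2-hydroxy-5-methoxyphenyl}-8-oxoocta-2,4,6-trienoic acid | COc1cc(C(=O)/C=C/C=C\C=C/C(=O)O)c(O)c([C@H](C)CC/C=C/C(=O)O)c1 | target

**Totals and risks**

Total step count: 12. Longest linear sequence: 12 steps (1 to 18; 5 and 17 are bought).

Steps most likely to fail:

- **Step 12 (the proposed new coupling).** Nickel may insert into the acyl C–O bond of 17, add in a 1,6 sense to give the 2Z,4E isomer, or be held by the enone and the phenoxide. The fallback uses known chemistry, sets out from 16 and comes back at 18. Stille coupling of ethyl (Z)-3-iodoacrylate with (Z)-1,2-bis(tributylstannyl)ethene (PdCl2(MeCN)2, DMF, rt) gives ethyl (2Z,4Z)-5-(tributylstannyl)penta-2,4-dienoate F1. Iodine in CH2Cl2 at 0 °C converts it with retention into ethyl (2Z,4Z)-5-iodopenta-2,4-dienoate F2. LiOH in THF/H2O at 0 °C gives (2Z,4Z)-5-iodopenta-2,4-dienoic acid F3. Palladium-catalysed Suzuki–Miyaura coupling of F3 with 16 (Pd(PPh3)4, TlOEt, THF/H2O, rt, dark) then gives 18 with retention at both partners.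

- **Step 3 (hydrovinylation next to a bulky silyloxy group).** The reaction may be slow or give a lower ee. The fallback sets out from 2 and comes back at 4. Horner–Wadsworth–Emmons reaction of 2 with triethyl phosphonoacetate (NaH, THF) gives ethyl (2E)-3-{2-[(tert-butyldimethylsilyl)oxy]-5-methoxyphenyl}prop-2-enoate F4. Reduction with iBu2AlH (CH2Cl2, −78 °C) gives (2E)-3-{2-[(tert-butyldimethylsilyl)oxy]-5-methoxyphenyl}prop-2-en-1-ol F5. CBr4/PPh3 gives {2-[(1E)-3-bromoprop-1-en-1-yl]-4-methoxyphenoxy}(tert-butyl)dimethylsilane F6. Copper-catalysed asymmetric allylic alkylation of F6 with MeMgBr (CuBr·SMe2, Taniaphos ligand antipode giving R, CH2Cl2, −75 °C) then gives 4 by SN2' attack.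

- **Step 9 (hydroboration beside a free hydroxyl and an enoate).** The zirconium hydride catalyst may be consumed or the conversion may stall. The fallback sets out from 12 and comes back at 15, so step 10 is skipped. Dess–Martin oxidation of 12 gives tert-butyl (2E,6R)-6-[5-methoxy-2-(methoxymethoxy)-3-(prop-2-ynoyl)phenyl]hept-2-enoate F7. Copper-catalysed conjugate protoboration of this ynone (B2pin2, CuCl, Xantphos, NaOtBu, MeOH, THF, −20 °C) gives 15 by syn addition; the ynone reacts far faster than the tert-butyl enoate.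

**Further compounds**

F1 | step 12 | ethyl (2Z,4Z)-5-(tributylstannyl)penta-2,4-dienoate | CCOC(=O)/C=C\C=C/[Sn](CCCC)(CCCC)CCCC
F2 | step 12 | ethyl (2Z,4Z)-5-iodopenta-2,4-dienoate | CCOC(=O)/C=C\C=C/I
F3 | step 12 | (2Z,4Z)-5-iodopenta-2,4-dienoic acid | OC(=O)/C=C\C=C/I
F4 | step 3 | ethyl (2E)-3-{2-[(tert-butyldimethylsilyl)oxy]-5-methoxyphenyl}prop-2-enoate | CCOC(=O)/C=C/c1cc(OC)ccc1O[Si](C)(C)C(C)(C)C
F5 | step 3 | (2E)-3-{2-[(tert-butyldimethylsilyl)oxy]-5-methoxyphenyl}prop-2-en-1-ol | OC/C=C/c1cc(OC)ccc1O[Si](C)(C)C(C)(C)C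
F6 | step 3 | {2-[(1E)-3-bromoprop-1-en-1-yl]-4-methoxyphenoxy}(tert-butyl)dimethylsilane | BrC/C=C/c1cc(OC)ccc1O[Si](C)(C)C(C)(C)C
F7 | step 9 | tert-butyl (2E,6R)-6-[5-methoxy-2-(methoxymethoxy)-3-(prop-2-ynoyl)phenyl]hept-2-enoate | COc1cc(C(=O)C#C)c(OCOC)c([C@H](C)CC/C=C/C(=O)OC(C)(C)C)c1
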